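**Retrosynthetic overview**
- Feature: the only ring is an 18-membered 1,5,9,13-tetraazacyclooctadecan-6-one. N1 and N13 are tertiary amides and N5 is the lactam NH, so N9 is the only basic nitrogen. N9 lies between the stereocentre C8 and the unbranched methylene C10, which is three carbons from N13.
- Last bond made, closing the only ring: N9–C10, read as a primary amine on C8 and an aldehyde at C10. Ring-closing reductive amination of the unprotected seco amino aldehyde gives the target directly.
- The amino aldehyde is stored as its N-Boc/diethyl acetal form, so one acid treatment frees both ends. This compound is cut at the N5–C6 amide into a C14 β-amino acid and a linear bis-amide amine.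
- β-Amino acid: C8 comes from the chiral pool (Boc-β-homoallylglycine) and the Z-alkene from Z-selective cross-metathesis with dec-1-ene.
- Chain: 5-aminopentan-1-ol (N1, C14–C18) is cyanoethylated (C2–C4, N5), acylated and oxidised. It is then reductively aminated with 3,3-diethoxypropan-1-amine (N13, C12–C10) and acylated again, and the nitrile is hydrogenated.

Key step: step 12

Assumption: compound 1 (Boc-L-β-homoallylglycine) is taken as a catalogue amino acid; it is the Arndt–Eistert homologue of Boc-L-allylglycine with unchanged spatial arrangement at the stereocentre.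

**Step 1**
Reactants: 1 (S)-3-[(tert-butoxycarbonyl)amino]hex-5-enoic acid
Product: 2 methyl (S)-3-[(tert-butoxycarbonyl)amino]hex-5-enoate
Conditions: MeI, KHCO3, DMF, rt
Reagents that add atoms: iodomethane, CI
Why: SN2 O-alkylation of the carboxylate masks the acid, which would otherwise protonate the Ru–C chelate of the catalyst in step 2, and the weak base leaves the NHBoc group and the stereocentre untouched.

**Step 2**
Reactants: 2 methyl (S)-3-[(tert-butoxycarbonyl)amino]hex-5-enoate; 3 dec-1-ene (4 equiv)
Product: 4 methyl (3S,5Z)-3-[(tert-butoxycarbonyl)amino]tetradec-5-enoate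
Conditions: cyclometalated Z-selective Grubbs catalyst Ru(NO3)(=CH-C6H4-2-OiPr)[C,C-chelating 1-(adamantane-1,2-diyl)-3-mesitylimidazolidin-2-ylidene] (C32H41N3O4Ru, 3 mol %), THF (0.5 M), 35 °C, ethene vented in an argon stream; AgNO3-silica polish if needed
Reagents that add atoms: none
Why: Z-selective olefin cross-metathesis, in which the side-bound ruthenacyclobutane of the chelated catalyst forces both substituents away from the N-mesityl group so that the cis alkene is released, while excess 3 and loss of ethene favour the cross product and allylglycine-type carbamate esters are tolerated substrates.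

**Step 3**
Reactants: 4 methyl (3S,5Z)-3-[(tert-butoxycarbonyl)amino]tetradec-5-enoate
Product: 5 (3S,5Z)-3-[(tert-butoxycarbonyl)amino]tetradec-5-enoic acid
Conditions: LiOH, THF/H2O (3:1), 0 °C to rt; then 1 M HCl to pH 3–4, 0 °C
Reagents that add atoms: lithium hydroxide, [Li+].[OH-]
Why: Acyl-oxygen saponification of an unhindered methyl ester is routine for Boc-β-amino esters and touches neither the carbamate, the Z-alkene nor the β-stereocentre.

**Step 4**
Reactants: 6 5-aminopentan-1-ol; 7 acrylonitrile (1.0 equiv)
Product: 8 3-[(5-hydroxypentyl)amino]propanenitrile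
Conditions: MeOH, 0 °C to rt
Reagents that add atoms: none
Why: Aza-Michael addition (cyanoethylation) stops after one addition because the β-aminonitrile nitrogen is less nucleophilic and more hindered than the primary amine, and the alcohol does not add without strong base.

**Step 5**
Reactants: 8 3-[(5-hydroxypentyl)amino]propanenitrile; 9 (S)-2-methylbutanoic acid
Product: 10 (2S)-N-(2-cyanoethyl)-N-(5-hydroxypentyl)-2-methylbutanamide
Conditions: EDC (free base), Oxyma, CH2Cl2, 0 °C to rt
Reagents that add atoms: none
Why: Carbodiimide amide coupling in which the amine outcompetes the primary alcohol in the absence of an acyl-transfer catalyst, and the α-centre of 9 is safe because it has no oxazolone pathway and no ketene-forming acid chloride/base pair is used.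

**Step 6**
Reactants: 10 (2S)-N-(2-cyanoethyl)-N-(5-hydroxypentyl)-2-methylbutanamide
Product: 11 (2S)-N-(2-cyanoethyl)-2-methyl-N-(5-oxopentyl)butanamide
Conditions: TEMPO (10 mol %), PhI(OAc)2, CH2Cl2, rt
Reagents that add atoms: none
Why: Oxoammonium oxidation stops at the aldehyde in the absence of water, and because the nitrogen is already an amide the 5-oxopentyl chain cannot close to a cyclic iminium.

**Step 7**
Reactants: 11 (2S)-N-(2-cyanoethyl)-2-methyl-N-(5-oxopentyl)butanamide; 12 3,3-diethoxypropan-1-amine (1.5 equiv)
Product: 14 (2S)-N-(2-cyanoethyl)-N-{5-[(3,3-diethoxypropyl)amino]pentyl}-2-methylbutanamide, via aldimine 13 (not isolated)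
Conditions: 3 Å MS, MeOH, rt; then NaBH4, 0 °C
Reagents that add atoms: none
Why: Stepwise reductive amination, in which the aldimine is formed fully with excess amine before the hydride is added so that double alkylation is suppressed, and the basic medium keeps nitrile, amide and acetal intact.

**Step 8**
Reactants: 14 (2S)-N-(2-cyanoethyl)-N-{5-[(3,3-diethoxypropyl)amino]pentyl}-2-methylbutanamide; 9 (S)-2-methylbutanoic acid
Product: 15 (2S)-N-(2-cyanoethyl)-N-(5-{(3,3-diethoxypropyl)[(2S)-2-methylbutanoyl]amino}pentyl)-2-methylbutanamide
Conditions: EDC (free base), Oxyma, CH2Cl2, 0 °C to rt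
Reagents that add atoms: none
Why: Carbodiimide amide coupling at the only N–H of 14 under anhydrous, nearly neutral conditions that neither open the acetal nor epimerise either acyl α-centre.

**Step 9**
Reactants: 15 (2S)-N-(2-cyanoethyl)-N-(5-{(3,3-diethoxypropyl)[(2S)-2-methylbutanoyl]amino}pentyl)-2-methylbutanamide
Product: 16 (2S)-N-(3-aminopropyl)-N-(5-{(3,3-diethoxypropyl)[(2S)-2-methylbutanoyl]amino}pentyl)-2-methylbutanamide
Conditions: H2 (4 bar), Raney Ni, 7 M NH3 in MeOH, rt
Reagents that add atoms: none
Why: Catalytic nitrile hydrogenation, in which ammonia intercepts the intermediate aldimine and so suppresses secondary-amine formation, the tertiary amides and the acetal are inert, and 16 is used at once to forestall an N-to-N acyl shift.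

**Step 10**
Reactants: 5 (3S,5Z)-3-[(tert-butoxycarbonyl)amino]tetradec-5-enoic acid; 16 (2S)-N-(3-aminopropyl)-N-(5-{(3,3-diethoxypropyl)[(2S)-2-methylbutanoyl]amino}pentyl)-2-methylbutanamide
Product: 17 N-Boc/diethyl acetal seco compound, the (3S,5Z)-3-(Boc-amino)tetradec-5-enamide of the primary amine of 16
Conditions: EDC (free base), Oxyma, CH2Cl2, 0 °C to rt; chromatography on Et3N-deactivated silica
Reagents that add atoms: none
Why: Carbodiimide amide coupling of a urethane-protected β-amino acid, whose stereocentre is not α to the activated carbonyl and so cannot epimerise, to the only free amine of 16.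

**Step 11**
Reactants: 17 N-Boc/diethyl acetal seco compound
Product: 18 seco amino aldehyde trifluoroacetate (ammonium at the C8 nitrogen, CHO at C10)
Conditions: TFA/CH2Cl2/H2O (10:10:1), 0 °C to rt, short contact; co-evaporation with toluene below 25 °C
Reagents that add atoms: water, O; trifluoroacetic acid, OC(=O)C(F)(F)F
Why: Boc acidolysis (loss of the tert-butyl cation, then decarboxylation) and acid hydrolysis of the acetal run in the same medium, protonation of the amine keeps it from condensing with the aldehyde before step 12, and brief exposure at or below room temperature spares the Z-alkene.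

**Step 12**
Reactants: 18 seco amino aldehyde trifluoroacetate
Product: 21 (8S)-1,13-bis[(2S)-2-methylbutanoyl]-8-[(2Z)-undec-2-en-1-yl]-1,5,9,13-tetraazacyclooctadecan-6-one (CNP0302576.1), via free amino aldehyde 19 (not isolated), via cyclic imine 20 (not isolated)
Conditions: iPr2NEt (to neutralise the salt), AcOH (5 equiv), 4 Å MS, ClCH2CH2Cl (1 mM), rt, several hours; then NaBH(OAc)3 (5 equiv), rt; aq. Na2CO3 work-up, chromatography
Reagents that add atoms: none
Why: Neutralisation frees the primary amine of 19, which adds to the C10 aldehyde to give a hemiaminal that loses water to the sieves; every event up to the imine is reversible, so open and oligomeric imines keep exchanging and, at a concentration chosen below the effective molarity expected for a strain-free large ring, should settle on monomeric 20, which AcOH protonates and NaBH(OAc)3 reduces irreversibly at C10. The closest known reaction type is the macrocyclising reductive amination of amino aldehydes used for polyamine and peptide macrocycles. The 18-membered ring closes in an 18-exo-trig mode by attack of N9 on the carbonyl carbon, and the hydride then saturates the endocyclic C10=N9 bond. No stereocentre is created, C8 is not enolisable, and the two acyl α-centres and the Z-alkene are inert to a weakly acidic borohydride. Chemoselectivity is built into the substrate, since N1 and N13 are tertiary amides and N5 is a secondary amide, so N9 is the only nucleophilic nitrogen. Ring over oligomer is secured by dilution combined with imine exchange, aldehyde reduction is avoided by adding the hydride only after equilibration, and a second alkylation of N9 is slowed by the branch at C8 and by the low concentration of remaining aldehyde.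

**Compound list**
1 | (S)-3-[(tert-butoxycarbonyl)amino]hex-5-enoic acid | C=CC[C@H](NC(=O)OC(C)(C)C)CC(=O)O | starting material
2 | methyl (S)-3-[(tert-butoxycarbonyl)amino]hex-5-enoate | C=CC[C@H](NC(=O)OC(C)(C)C)CC(=O)OC | intermediate
3 | dec-1-ene | CCCCCCCCC=C | starting material
4 | methyl (3S,5Z)-3-[(tert-butoxycarbonyl)amino]tetradec-5-enoate | CCCCCCCC/C=C\C[C@H](NC(=O)OC(C)(C)C)CC(=O)OC | intermediate
5 | (3S,5Z)-3-[(tert-butoxycarbonyl)amino]tetradec-5-enoic acid | CCCCCCCC/C=C\C[C@H](NC(=O)OC(C)(C)C)CC(=O)O | intermediate
6 | 5-aminopentan-1-ol | NCCCCCO | starting material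
7 | acrylonitrile | C=CC#N | starting material
8 | 3-[(5-hydroxypentyl)amino]propanenitrile | N#CCCNCCCCCO | intermediate
9 | (S)-2-methylbutanoic acid | CC[C@H](C)C(=O)O | starting material
10 | (2S)-N-(2-cyanoethyl)-N-(5-hydroxypentyl)-2-methylbutanamide | CC[C@H](C)C(=O)N(CCC#N)CCCCCO | intermediate
11 | (2S)-N-(2-cyanoethyl)-2-methyl-N-(5-oxopentyl)butanamide | CC[C@H](C)C(=O)N(CCC#N)CCCCC=O | intermediate
12 | 3,3-diethoxypropan-1-amine | CCOC(CCN)OCC | starting material
13 | aldimine of 11 with 12 (not isolated) | CC[C@H](C)C(=O)N(CCC#N)CCCCC=NCCC(OCC)OCC | intermediate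
14 | (2S)-N-(2-cyanoethyl)-N-{5-[(3,3-diethoxypropyl)amino]pentyl}-2-methylbutanamide | CC[C@H](C)C(=O)N(CCC#N)CCCCCNCCC(OCC)OCC | intermediate
15 | (2S)-N-(2-cyanoethyl)-N-(5-{(3,3-diethoxypropyl)[(2S)-2-methylbutanoyl]amino}pentyl)-2-methylbutanamide | CC[C@H](C)C(=O)N(CCC#N)CCCCCN(CCC(OCC)OCC)C(=O)[C@@H](C)CC | intermediate
16 | (2S)-N-(3-aminopropyl)-N-(5-{(3,3-diethoxypropyl)[(2S)-2-methylbutanoyl]amino}pentyl)-2-methylbutanamide | CC[C@H](C)C(=O)N(CCCN)CCCCCN(CCC(OCC)OCC)C(=O)[C@@H](C)CC | intermediate
17 | N-Boc/diethyl acetal seco compound | CCCCCCCC/C=C\C[C@H](NC(=O)OC(C)(C)C)CC(=O)NCCCN(C(=O)[C@@H](C)CC)CCCCCN(C(=O)[C@@H](C)CC)CCC(OCC)OCC | intermediate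
18 | seco amino aldehyde trifluoroacetate | CCCCCCCC/C=C\C[C@H](N)CC(=O)NCCCN(C(=O)[C@@H](C)CC)CCCCCN(C(=O)[C@@H](C)CC)CCC=O.OC(=O)C(F)(F)F | intermediate
19 | free seco amino aldehyde (not isolated) | CCCCCCCC/C=C\C[C@H](N)CC(=O)NCCCN(C(=O)[C@@H](C)CC)CCCCCN(C(=O)[C@@H](C)CC)CCC=O | intermediate
20 | 18-membered cyclic imine, C10=N9 (not isolated) | CCCCCCCC/C=C\C[C@H]1CC(=O)NCCCN(C(=O)[C@@H](C)CC)CCCCCN(C(=O)[C@@H](C)CC)CCC=N1 | intermediate
21 | (8S)-1,13-bis[(2S)-2-methylbutanoyl]-8-[(2Z)-undec-2-en-1-yl]-1,5,9,13-tetraazacyclooctadecan-6-one | CCCCCCCC/C=C\C[C@H]1CC(=O)NCCCN(C(=O)[C@@H](C)CC)CCCCCN(C(=O)[C@@H](C)CC)CCCN1 | target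

**Step count**
- Total step count: 12.
- Longest linear sequence: 9 (steps 4–12, from 5-aminopentan-1-ol).

**Steps most likely to fail**

1. **Step 12.**
   - What may go wrong: intermolecular condensation may outrun ring closure, so that reduction fixes oligomeric amines. The hydride may reduce the aldehyde before it condenses. N9 may be alkylated a second time. The C10–C12 arm may be lost by β-elimination of the amide from the enamine tautomer. The imine may also rest as a transannular aminal with N5.
   - Fallback: it sets out from 18, makes the same N9–C10 bond by irreversible alkylation, and returns at 21.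
   - Schotten–Baumann sulfonylation of 18 with 2-nitrobenzenesulfonyl chloride (CH2Cl2/aq. NaHCO3, 0 °C) should give the N-nosyl seco amino aldehyde F1.
   - NaBH4 in MeOH at 0 °C should reduce F1 to the N-nosyl seco amino alcohol F2.
   - Fukuyama–Mitsunobu ring closure (PPh3, diisopropyl azodicarboxylate, THF/toluene, slow addition at high dilution) should give the N9-nosyl macrocycle F3.
   - PhSH/K2CO3 in MeCN under argon then removes the sulfonyl group to give 21.

2. **Step 2.**
   - What may go wrong: carbamate or ester carbonyl chelation to ruthenium may stall turnover. Homodimerisation of either partner may consume material. Secondary metathesis may erode the Z geometry.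
   - Fallback: it sets out from 2, builds the alkene by olefination, and returns at 4.
   - Ozonolysis of 2 (O3, CH2Cl2, −78 °C; Me2S) should give methyl (3S)-3-[(tert-butoxycarbonyl)amino]-5-oxopentanoate F4.
   - F4 is added at −78 °C to the unstabilised ylide nonylidene(triphenyl)phosphorane F5, generated from nonyltriphenylphosphonium bromide with NaN(SiMe3)2 in THF.
   - The kinetically controlled Wittig reaction under lithium-free conditions should deliver the Z-alkene 4.

3. **Step 11.**
   - What may go wrong: the simultaneous unmasking may be uneven, with incomplete acetal hydrolysis. TFA may add across the alkene or the alkene may be tert-butylated on longer exposure. The aldehyde may undergo acid-promoted aldol or elimination chemistry, and the salt may self-condense while it is concentrated.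
   - Fallback: it sets out from 17, frees the two ends one after the other through an isolable, purifiable intermediate, and returns at 19.
   - PPTS in acetone/H2O at 40 °C should hydrolyse only the acetal and give the N-Boc seco amino aldehyde F6.
   - 4 M HCl in dioxane at 0 °C should then remove the Boc group to give the seco amino aldehyde hydrochloride F7.
   - F7 is evaporated and neutralised in the flask of step 12 to give 19.

**Further compounds**
F1 | step 12 | N-nosyl seco amino aldehyde | CCCCCCCC/C=C\C[C@H](NS(=O)(=O)c1ccccc1[N+](=O)[O-])CC(=O)NCCCN(C(=O)[C@@H](C)CC)CCCCCN(C(=O)[C@@H](C)CC)CCC=O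
F2 | step 12 | N-nosyl seco amino alcohol | CCCCCCCC/C=C\C[C@H](NS(=O)(=O)c1ccccc1[N+](=O)[O-])CC(=O)NCCCN(C(=O)[C@@H](C)CC)CCCCCN(C(=O)[C@@H](C)CC)CCCO
F3 | step 12 | N9-nosyl macrocycle | CCCCCCCC/C=C\C[C@H]1CC(=O)NCCCN(C(=O)[C@@H](C)CC)CCCCCN(C(=O)[C@@H](C)CC)CCCN1S(=O)(=O)c2ccccc2[N+](=O)[O-]
F4 | step 2 | methyl (3S)-3-[(tert-butoxycarbonyl)amino]-5-oxopentanoate | O=CC[C@H](NC(=O)OC(C)(C)C)CC(=O)OC
F5 | step 2 | nonylidene(triphenyl)phosphorane | CCCCCCCCC=P(c1ccccc1)(c1ccccc1)c1ccccc1
F6 | step 11 | N-Boc seco amino aldehyde | CCCCCCCC/C=C\C[C@H](NC(=O)OC(C)(C)C)CC(=O)NCCCN(C(=O)[C@@H](C)CC)CCCCCN(C(=O)[C@@H](C)CC)CCC=O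
F7 | step 11 | seco amino aldehyde hydrochloride | CCCCCCCC/C=C\C[C@H](N)CC(=O)NCCCN(C(=O)[C@@H](C)CC)CCCCCN(C(=O)[C@@H](C)CC)CCC=O.Cl
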